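**Plan**

- Retrosynthesis cuts, in this order: the two O–S bonds, the C7=C8 and C7'=C8' double bonds (C20 dialdehyde plus two identical C10 ring sulfones), the C3–O and C4–O bonds of each ring (back to a C3=C4 cyclohexene), and the C5–C6 and C1–C2 ring bonds (diene plus enal).
- Forward: the six-membered ring arises first by Diels–Alder reaction, is set trans, resolved and cis-hydroxylated. O4 and O3 are told apart as TES and TBS ethers and the ester carbon becomes the C7 sulfone. Two rings are then joined to the C20 chain in one twofold Julia–Kocienski olefination, and O4 is sulfated last.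
- Enabling feature: in each end ring the C3 oxygen is axial and syn to the axial methyl on C1 while the C4 oxygen is equatorial, so the cis-3,4-diol lies on the more hindered face of a C3=C4 cyclohexene, the face a Woodward hydroxylation reaches.
- Stereochemistry: C5/C6 trans by thermodynamic epimerization, absolute configuration by salt resolution, C3/C4 by the substrate-controlled hydroxylation, chain geometry from all-E crocetin dialdehyde plus E-selective olefination.

Key step: step 7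

Remarks on the chemistry:
- Ring positions in the discussion follow carotenoid numbering (C1 gem-dimethyl carbon, C3 and C4 oxygenated carbons, C5 methyl-bearing carbon, C6 carbon bearing C7); compound names use systematic locants.
- In step 4 whichever enantiomer of 1-phenylethylamine forms the less soluble salt with the (1R,2S) acid is used.
- The target is drawn as the free bis(hydrogen sulfate); it is assumed to be released by proton exchange at the very end and kept cold and dilute, the pyridinium salt 25 being the form to store.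

**Route**

Step 1
Reactants: 1 (E)-penta-1,3-diene; 2 3-methylbut-2-enal
Product: 3 rac-(1S,2S)-2,6,6-trimethylcyclohex-3-ene-1-carbaldehyde (cis)
Conditions: 1 (2 equiv), AlCl3 (0.2 equiv), CH2Cl2, −20 °C → rt
Reagents that add atoms: none
Why: Lewis acid-catalysed Diels–Alder reaction in which the CH2 terminus of the diene bonds to the β-carbon of the AlCl3-bound enal ("ortho" regiochemistry) and the endo transition state places the formyl group cis to the ring methyl; any trans isomer formed alongside is carried on, since step 2 converges both.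

Step 2
Reactants: 3 rac-(1S,2S)-2,6,6-trimethylcyclohex-3-ene-1-carbaldehyde
Product: 4 rac-(1R,2S)-2,6,6-trimethylcyclohex-3-ene-1-carbaldehyde (trans)
Conditions: NaOMe (0.1 equiv), MeOH, rt
Reagents that add atoms: none
Why: Base-mediated epimerization through the enolate at the formyl-bearing carbon should settle on the diequatorial trans isomer, and the ring alkene cannot move into conjugation because it is γ,δ to the carbonyl.

Step 3
Reactants: 4 rac-(1R,2S)-2,6,6-trimethylcyclohex-3-ene-1-carbaldehyde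
Product: 5 rac-(1R,2S)-2,6,6-trimethylcyclohex-3-ene-1-carboxylic acid
Conditions: NaClO2, NaH2PO4, 2-methylbut-2-ene, t-BuOH/H2O, 0 °C → rt
Reagents that add atoms: sodium chlorite, [Na+].[O-]Cl=O
Why: Pinnick oxidation converts the hindered aldehyde into the acid while the scavenger alkene intercepts hypochlorous acid, so the ring alkene and the trans relationship are kept.

Step 4
Reactants: 5 rac-(1R,2S)-2,6,6-trimethylcyclohex-3-ene-1-carboxylic acid; 6 1-phenylethylamine (the enantiomer that crystallizes with the (1R,2S) acid)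
Product: 7 1-phenylethylammonium (1R,2S)-2,6,6-trimethylcyclohex-3-ene-1-carboxylate
Conditions: 6 (1.0 equiv), acetone, reflux → 5 °C; recrystallization from acetone to constant rotation
Reagents that add atoms: none
Why: Classical resolution by fractional crystallization of diastereomeric ammonium carboxylates is expected to deliver the salt of the (1R,2S) acid, which fixes the absolute configuration that all later centres follow.

Step 5
Reactants: 7 1-phenylethylammonium (1R,2S)-2,6,6-trimethylcyclohex-3-ene-1-carboxylate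
Product: 8 (1R,2S)-2,6,6-trimethylcyclohex-3-ene-1-carboxylic acid
Conditions: 1 M HCl, Et2O, 0 °C
Reagents that add atoms: none
Why: Acid–base partition (protonation of the carboxylate) frees the acid from its ammonium salt without touching a stereocentre.

Step 6
Reactants: 8 (1R,2S)-2,6,6-trimethylcyclohex-3-ene-1-carboxylic acid
Product: 9 methyl (1R,2S)-2,6,6-trimethylcyclohex-3-ene-1-carboxylate
Conditions: MeI, K2CO3, DMF, rt
Reagents that add atoms: iodomethane, CI
Why: O-alkylation of the carboxylate (SN2 at iodomethane) avoids the slow Fischer esterification of this doubly flanked carboxyl group and is too weakly basic to epimerize the ester α-carbon.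

Step 7
Reactants: 9 methyl (1R,2S)-2,6,6-trimethylcyclohex-3-ene-1-carboxylate
Product: 13 methyl (1R,2R,3S,4R)-4-acetoxy-3-hydroxy-2,6,6-trimethylcyclohexane-1-carboxylate, via trans-diaxial iodo acetate 10 (not isolated), via dioxolanylium acetate 11 (not isolated), via orthoacid 12 (not isolated)
Conditions: I2 (1.05 equiv), AgOAc (2.2 equiv), AcOH, rt, dark; then AcOH/H2O, 90 °C
Reagents that add atoms: silver acetate, CC(=O)[O-].[Ag+]; water, O
Why: Woodward cis-hydroxylation: acetyl hypoiodite from I2 and AgOAc forms the iodonium ion on the alkene face anti to the axial C1 methyl, acetate opens it from the other face trans-diaxially at C3 to give 10, and the carbonyl oxygen of that acetate then displaces the antiperiplanar axial iodide at C4 (silver-assisted, inversion) to give the cis-fused dioxolanylium ion 11, which water traps as orthoacid 12 and which collapses to the hydroxy acetate. The closest known case is the same reaction on steroidal 2-enes with an angular methyl group, where the cis-diol is delivered to the methyl-bearing face, the opposite of what OsO4 gives. No ring is kept in the product; the transient dioxolanylium ring closes by a 5-exo-tet displacement. The C3 stereocentre is set by backside attack of acetate on the iodonium ion and the C4 stereocentre by inversion of the C–I bond, so both oxygens finish on the face of C7 and trans to the C5 methyl, and the same cation 11 results even if acetate first attacks C4. The step needs facial selectivity and a single monoacetate: the axial C1 methyl disfavours an iodonium ion or a syn-axial iodine on its own face while tolerating the small syn-axial oxygen, and 12 is expected to break its bond to the equatorial oxygen, leaving the acetate on axial O3 and the O4 hydroxyl free for later sulfation.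

Step 8
Reactants: 13 methyl (1R,2R,3S,4R)-4-acetoxy-3-hydroxy-2,6,6-trimethylcyclohexane-1-carboxylate
Product: 14 methyl (1R,2R,3S,4R)-4-acetoxy-2,6,6-trimethyl-3-[(triethylsilyl)oxy]cyclohexane-1-carboxylate
Conditions: TESOTf (1.1 equiv), 2,6-lutidine, CH2Cl2, −78 °C
Reagents that add atoms: triethylsilyl trifluoromethanesulfonate, CC[Si](CC)(CC)OS(=O)(=O)C(F)(F)F
Why: Silyl ether formation at the free equatorial O4 hydroxyl with a silyl triflate under cold, weakly basic, non-nucleophilic conditions should be fast enough to outrun O3-to-O4 acetyl migration.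

Step 9
Reactants: 14 methyl (1R,2R,3S,4R)-4-acetoxy-2,6,6-trimethyl-3-[(triethylsilyl)oxy]cyclohexane-1-carboxylate
Product: 15 (1R,2S,3R,4R)-4-(hydroxymethyl)-3,5,5-trimethyl-2-[(triethylsilyl)oxy]cyclohexan-1-ol
Conditions: LiAlH4, Et2O, 0 °C → rt; aq. KNaC4H4O6 (potassium sodium tartrate)
Reagents that add atoms: none
Why: LiAlH4 reduction turns the methyl ester into the C7 primary alcohol and cleaves the acetate in the same operation, while the TES ether is inert to hydride.

Step 10
Reactants: 15 (1R,2S,3R,4R)-4-(hydroxymethyl)-3,5,5-trimethyl-2-[(triethylsilyl)oxy]cyclohexan-1-ol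
Product: 16 (1R,2S,3R,4R)-3,5,5-trimethyl-4-{[(1-phenyl-1H-tetrazol-5-yl)sulfanyl]methyl}-2-[(triethylsilyl)oxy]cyclohexan-1-ol
Conditions: 1-phenyl-1H-tetrazole-5-thiol, PPh3, DIAD, THF, 0 °C → rt
Reagents that add atoms: 1-phenyl-1H-tetrazole-5-thiol, Sc1nnnn1-c1ccccc1
Why: Mitsunobu thioetherification activates only the primary C7 hydroxyl for SN2 displacement by the acidic thiol, the axial O3 hydroxyl (syn-axial to a methyl and next to the silyl ether) being too hindered to react.

Step 11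
Reactants: 16 (1R,2S,3R,4R)-3,5,5-trimethyl-4-{[(1-phenyl-1H-tetrazol-5-yl)sulfanyl]methyl}-2-[(triethylsilyl)oxy]cyclohexan-1-ol
Product: 17 5-({[(1R,2R,3S,4R)-4-[(tert-butyldimethylsilyl)oxy]-2,6,6-trimethyl-3-[(triethylsilyl)oxy]cyclohexyl]methyl}sulfanyl)-1-phenyl-1H-tetrazole
Conditions: TBSOTf (1.5 equiv), 2,6-lutidine, CH2Cl2, 0 °C → rt
Reagents that add atoms: tert-butyldimethylsilyl trifluoromethanesulfonate, CC(C)(C)[Si](C)(C)OS(=O)(=O)C(F)(F)F
Why: Silyl ether formation with the reactive silyl triflate is what the hindered axial O3 hydroxyl requires, and the TES ether and the thioether tolerate it.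

Step 12
Reactants: 17 5-({[(1R,2R,3S,4R)-4-[(tert-butyldimethylsilyl)oxy]-2,6,6-trimethyl-3-[(triethylsilyl)oxy]cyclohexyl]methyl}sulfanyl)-1-phenyl-1H-tetrazole
Product: 19 5-({[(1R,2R,3S,4R)-4-[(tert-butyldimethylsilyl)oxy]-2,6,6-trimethyl-3-[(triethylsilyl)oxy]cyclohexyl]methyl}sulfonyl)-1-phenyl-1H-tetrazole, via sulfoxide 18 (not isolated)
Conditions: mCPBA (3 equiv), NaHCO3, CH2Cl2, 0 °C → rt
Reagents that add atoms: 3-chloroperoxybenzoic acid, OOC(=O)c1cccc(Cl)c1
Why: Peracid oxidation of the sulfide through the sulfoxide to the sulfone, buffered with NaHCO3 so that the acid-labile TES ether survives.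

Step 13
Reactants: 19 5-({[(1R,2R,3S,4R)-4-[(tert-butyldimethylsilyl)oxy]-2,6,6-trimethyl-3-[(triethylsilyl)oxy]cyclohexyl]methyl}sulfonyl)-1-phenyl-1H-tetrazole (2.3 equiv); 20 crocetin dialdehyde
Product: 22 (all-E,3R,4S,5R,6R,3'R,4'S,5'R,6'R)-3,3'-bis[(tert-butyldimethylsilyl)oxy]-4,4'-bis[(triethylsilyl)oxy]-5,6,5',6'-tetrahydro-β,β-carotene, via mono-olefinated apocarotenal 21 (not isolated)
Conditions: 19, KN(SiMe3)2 (2.4 equiv), DME, −60 °C; then 20 in THF, −60 °C → rt; aq. NH4Cl; dark, argon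
Reagents that add atoms: none
Why: Twofold Julia–Kocienski olefination, in which the metalated tetrazolyl sulfone adds to each non-enolizable enal terminus and Smiles rearrangement with loss of SO2 and the tetrazololate forms the C7=C8 and C7'=C8' double bonds, the potassium counter-ion in an ethereal solvent favouring E geometry; no ring stereocentre is involved.

Step 14
Reactants: 22 (all-E,3R,4S,5R,6R,3'R,4'S,5'R,6'R)-3,3'-bis[(tert-butyldimethylsilyl)oxy]-4,4'-bis[(triethylsilyl)oxy]-5,6,5',6'-tetrahydro-β,β-carotene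
Product: 23 (all-E,3R,4S,5R,6R,3'R,4'S,5'R,6'R)-3,3'-bis[(tert-butyldimethylsilyl)oxy]-5,6,5',6'-tetrahydro-β,β-carotene-4,4'-diol
Conditions: PPTS (0.3 equiv), MeOH/CH2Cl2, 0 °C, dark
Reagents that add atoms: none
Why: Acid-catalysed methanolysis of silyl ethers removes the two secondary TES groups much faster than the hindered TBS groups, so only O4 and O4' are exposed.

Step 15
Reactants: 23 (all-E,3R,4S,5R,6R,3'R,4'S,5'R,6'R)-3,3'-bis[(tert-butyldimethylsilyl)oxy]-5,6,5',6'-tetrahydro-β,β-carotene-4,4'-diol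
Product: 24 bis(pyridinium) (all-E,3R,4S,5R,6R,3'R,4'S,5'R,6'R)-3,3'-bis[(tert-butyldimethylsilyl)oxy]-5,6,5',6'-tetrahydro-β,β-carotene-4,4'-diyl disulfate
Conditions: SO3·pyridine (8 equiv), pyridine, rt, dark
Reagents that add atoms: sulfur trioxide–pyridine complex, [O-]S(=O)(=O)[n+]1ccccc1
Why: O-sulfation of the equatorial secondary alcohols with the sulfur trioxide–pyridine complex, a reagent mild enough for carotenoid polyenes, while O3 stays blocked as its TBS ether.

Step 16
Reactants: 24 bis(pyridinium) (all-E,3R,4S,5R,6R,3'R,4'S,5'R,6'R)-3,3'-bis[(tert-butyldimethylsilyl)oxy]-5,6,5',6'-tetrahydro-β,β-carotene-4,4'-diyl disulfate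
Product: 26 (all-E,3R,4S,5R,6R,3'R,4'S,5'R,6'R)-3,3'-dihydroxy-5,6,5',6'-tetrahydro-β,β-carotene-4,4'-diyl bis(hydrogen sulfate), via bis(pyridinium) salt 25 (not isolated)
Conditions: HF·pyridine, pyridine, THF, 0 °C → rt; then sulfonic acid cation-exchange resin (H+ form), MeOH/H2O, 0 °C
Reagents that add atoms: none
Why: Fluoride-mediated desilylation frees the axial O3 hydroxyls without touching the sulfate monoesters, and proton exchange of the pyridinium counter-ions gives the bis(hydrogen sulfate).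

**Compound list**

1 | (E)-penta-1,3-diene | C=C/C=C/C | starting material
2 | 3-methylbut-2-enal | CC(C)=CC=O | starting material
3 | rac-(1S,2S)-2,6,6-trimethylcyclohex-3-ene-1-carbaldehyde (cis; racemate, one enantiomer drawn) | O=C[C@H]1[C@@H](C)C=CCC1(C)C | intermediate
4 | rac-(1R,2S)-2,6,6-trimethylcyclohex-3-ene-1-carbaldehyde (trans; racemate, one enantiomer drawn) | O=C[C@@H]1[C@@H](C)C=CCC1(C)C | intermediate
5 | rac-(1R,2S)-2,6,6-trimethylcyclohex-3-ene-1-carboxylic acid (trans; racemate, one enantiomer drawn) | OC(=O)[C@@H]1[C@@H](C)C=CCC1(C)C | intermediate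
6 | 1-phenylethylamine (single enantiomer; drawn without its configuration here and in 7) | CC(N)c1ccccc1 | starting material
7 | 1-phenylethylammonium (1R,2S)-2,6,6-trimethylcyclohex-3-ene-1-carboxylate | CC([NH3+])c1ccccc1.[O-]C(=O)[C@@H]1[C@@H](C)C=CCC1(C)C | intermediate
8 | (1R,2S)-2,6,6-trimethylcyclohex-3-ene-1-carboxylic acid (single enantiomer) | OC(=O)[C@@H]1[C@@H](C)C=CCC1(C)C | intermediate
9 | methyl (1R,2S)-2,6,6-trimethylcyclohex-3-ene-1-carboxylate | COC(=O)[C@@H]1[C@@H](C)C=CCC1(C)C | intermediate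
10 | methyl (1R,2R,3R,4R)-4-acetoxy-3-iodo-2,6,6-trimethylcyclohexane-1-carboxylate (trans-diaxial iodo acetate) | COC(=O)[C@@H]1[C@@H](C)[C@@H](I)[C@H](OC(C)=O)CC1(C)C | intermediate
11 | cis-fused 2-methyl-1,3-dioxolan-2-ylium ion spanning C3 and C4 on the face of C7, acetate salt | COC(=O)[C@@H]1[C@@H](C)[C@@H]2OC(C)=[O+][C@@H]2CC1(C)C.CC(=O)[O-] | intermediate
12 | cis-fused 2-hydroxy-2-methyl-1,3-dioxolane (orthoacid; configuration at the orthoester carbon not defined) | COC(=O)[C@@H]1[C@@H](C)[C@@H]2OC(C)(O)O[C@@H]2CC1(C)C | intermediate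
13 | methyl (1R,2R,3S,4R)-4-acetoxy-3-hydroxy-2,6,6-trimethylcyclohexane-1-carboxylate | COC(=O)[C@@H]1[C@@H](C)[C@H](O)[C@H](OC(C)=O)CC1(C)C | intermediate
14 | methyl (1R,2R,3S,4R)-4-acetoxy-2,6,6-trimethyl-3-[(triethylsilyl)oxy]cyclohexane-1-carboxylate | COC(=O)[C@@H]1[C@@H](C)[C@H](O[Si](CC)(CC)CC)[C@H](OC(C)=O)CC1(C)C | intermediate
15 | (1R,2S,3R,4R)-4-(hydroxymethyl)-3,5,5-trimethyl-2-[(triethylsilyl)oxy]cyclohexan-1-ol | OC[C@@H]1[C@@H](C)[C@H](O[Si](CC)(CC)CC)[C@H](O)CC1(C)C | intermediate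
16 | (1R,2S,3R,4R)-3,5,5-trimethyl-4-{[(1-phenyl-1H-tetrazol-5-yl)sulfanyl]methyl}-2-[(triethylsilyl)oxy]cyclohexan-1-ol | c1ccccc1-n1nnnc1SC[C@@H]2[C@@H](C)[C@H](O[Si](CC)(CC)CC)[C@H](O)CC2(C)C | intermediate
17 | 5-({[(1R,2R,3S,4R)-4-[(tert-butyldimethylsilyl)oxy]-2,6,6-trimethyl-3-[(triethylsilyl)oxy]cyclohexyl]methyl}sulfanyl)-1-phenyl-1H-tetrazole | c1ccccc1-n1nnnc1SC[C@@H]2[C@@H](C)[C@H](O[Si](CC)(CC)CC)[C@H](O[Si](C)(C)C(C)(C)C)CC2(C)C | intermediate
18 | sulfoxide of 17 (configuration at sulfur not defined) | c1ccccc1-n1nnnc1S(=O)C[C@@H]2[C@@H](C)[C@H](O[Si](CC)(CC)CC)[C@H](O[Si](C)(C)C(C)(C)C)CC2(C)C | intermediate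
19 | 5-({[(1R,2R,3S,4R)-4-[(tert-butyldimethylsilyl)oxy]-2,6,6-trimethyl-3-[(triethylsilyl)oxy]cyclohexyl]methyl}sulfonyl)-1-phenyl-1H-tetrazole | c1ccccc1-n1nnnc1S(=O)(=O)C[C@@H]2[C@@H](C)[C@H](O[Si](CC)(CC)CC)[C@H](O[Si](C)(C)C(C)(C)C)CC2(C)C | intermediate
20 | crocetin dialdehyde (all-E) | O=C/C(C)=C/C=C/C(C)=C/C=C/C=C(C)/C=C/C=C(C)/C=O | starting material
21 | (all-E,3R,4S,5R,6R)-3-[(tert-butyldimethylsilyl)oxy]-4-[(triethylsilyl)oxy]-5,6-dihydro-8'-apo-β-caroten-8'-al | CC(/C=C/C=C(C)/C=C/[C@@H]1[C@@H](C)[C@H](O[Si](CC)(CC)CC)[C@H](O[Si](C)(C)C(C)(C)C)CC1(C)C)=C\C=C\C=C(C)\C=C\C=C(C)\C=O | intermediate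
22 | (all-E,3R,4S,5R,6R,3'R,4'S,5'R,6'R)-3,3'-bis[(tert-butyldimethylsilyl)oxy]-4,4'-bis[(triethylsilyl)oxy]-5,6,5',6'-tetrahydro-β,β-carotene | CC(/C=C/C=C(C)/C=C/[C@@H]1[C@@H](C)[C@H](O[Si](CC)(CC)CC)[C@H](O[Si](C)(C)C(C)(C)C)CC1(C)C)=C\C=C\C=C(C)\C=C\C=C(C)\C=C\[C@@H]1[C@@H](C)[C@H](O[Si](CC)(CC)CC)[C@H](O[Si](C)(C)C(C)(C)C)CC1(C)C | intermediate
23 | (all-E,3R,4S,5R,6R,3'R,4'S,5'R,6'R)-3,3'-bis[(tert-butyldimethylsilyl)oxy]-5,6,5',6'-tetrahydro-β,β-carotene-4,4'-diol | CC(/C=C/C=C(C)/C=C/[C@@H]1[C@@H](C)[C@H](O)[C@H](O[Si](C)(C)C(C)(C)C)CC1(C)C)=C\C=C\C=C(C)\C=C\C=C(C)\C=C\[C@@H]1[C@@H](C)[C@H](O)[C@H](O[Si](C)(C)C(C)(C)C)CC1(C)C | intermediate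
24 | bis(pyridinium) (all-E,3R,4S,5R,6R,3'R,4'S,5'R,6'R)-3,3'-bis[(tert-butyldimethylsilyl)oxy]-5,6,5',6'-tetrahydro-β,β-carotene-4,4'-diyl disulfate | CC(/C=C/C=C(C)/C=C/[C@@H]1[C@@H](C)[C@H](OS(=O)(=O)[O-])[C@H](O[Si](C)(C)C(C)(C)C)CC1(C)C)=C\C=C\C=C(C)\C=C\C=C(C)\C=C\[C@@H]1[C@@H](C)[C@H](OS(=O)(=O)[O-])[C@H](O[Si](C)(C)C(C)(C)C)CC1(C)C.c1cc[nH+]cc1.c1cc[nH+]cc1 | intermediate
25 | bis(pyridinium) (all-E,3R,4S,5R,6R,3'R,4'S,5'R,6'R)-3,3'-dihydroxy-5,6,5',6'-tetrahydro-β,β-carotene-4,4'-diyl disulfate | CC(/C=C/C=C(C)/C=C/[C@@H]1[C@@H](C)[C@H](OS(=O)(=O)[O-])[C@H](O)CC1(C)C)=C\C=C\C=C(C)\C=C\C=C(C)\C=C\[C@@H]1[C@@H](C)[C@H](OS(=O)(=O)[O-])[C@H](O)CC1(C)C.c1cc[nH+]cc1.c1cc[nH+]cc1 | intermediate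
26 | (all-E,3R,4S,5R,6R,3'R,4'S,5'R,6'R)-3,3'-dihydroxy-5,6,5',6'-tetrahydro-β,β-carotene-4,4'-diyl bis(hydrogen sulfate) | CC(/C=C/C=C(C)/C=C/[C@@H]1[C@@H](C)[C@H](OS(=O)(=O)O)[C@H](O)CC1(C)C)=C\C=C\C=C(C)\C=C\C=C(C)\C=C\[C@@H]1[C@@H](C)[C@H](OS(=O)(=O)O)[C@H](O)CC1(C)C | target

**Totals and risks**

Total step count: 16. Longest linear sequence: 16 steps (from 1 and 2 to 26; 20 enters at step 13).

Steps most likely to fail:

1. Step 7. The iodonium ion may be opened productively on the wrong face, the ester carbonyl may compete with acetate as the internal nucleophile, or the monoacetate may scramble between O3 and O4 in hot acetic acid. The fallback sets out from 9 and comes back at 13. Epoxidation with mCPBA on the face anti to the axial C1 methyl should give methyl (1R,2R,3R,4S)-3,4-epoxy-2,6,6-trimethylcyclohexane-1-carboxylate F1. Acetolysis (AcOH, catalytic H2SO4, rt) should open the oxirane trans-diaxially at carotenoid C3 to give methyl (1R,2R,3R,4R)-4-acetoxy-3-hydroxy-2,6,6-trimethylcyclohexane-1-carboxylate F2, in which the axial O3 acetate is fixed by the mechanism. Dess–Martin oxidation should then give methyl (1R,2R,4R)-4-acetoxy-2,6,6-trimethyl-3-oxocyclohexane-1-carboxylate F3. Finally NaBH4 (MeOH, −40 °C, acetic acid quench) should deliver hydride axially, anti to the neighbouring axial acetate, and set the equatorial C4 hydroxyl of 13.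

2. Step 13. The second olefination by the hindered β-branched sulfonyl anion may stall at the mono-adduct, and E geometry may erode at the two new double bonds. The fallback sets out from 15 and comes back at 22. Appel iodination (I2, PPh3, imidazole) of the primary hydroxyl should give (1R,2S,3R,4R)-4-(iodomethyl)-3,5,5-trimethyl-2-[(triethylsilyl)oxy]cyclohexan-1-ol F4. TBSOTf and 2,6-lutidine should protect O3 to give tert-butyl{[(1R,2S,3R,4R)-4-(iodomethyl)-3,5,5-trimethyl-2-[(triethylsilyl)oxy]cyclohexyl]oxy}dimethylsilane F5. Heating with PPh3 should give {[(1R,2R,3S,4R)-4-[(tert-butyldimethylsilyl)oxy]-2,6,6-trimethyl-3-[(triethylsilyl)oxy]cyclohexyl]methyl}triphenylphosphonium iodide F6. Its ylide (NaN(SiMe3)2, THF) should undergo a twofold Wittig reaction with 20 to give mainly the (7Z,7'Z) isomer of 22 F7. Iodine-catalysed equilibration in daylight should convert this into all-E 22; the same equilibration can be applied to Z-containing material from step 13.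

3. Step 16. Desilylation of the hindered axial O3 silyl ether next to an anionic sulfate may be sluggish, and long acid contact may cost sulfate by solvolysis or isomerize the polyene. The fallback sets out from 22 and comes back at 26. Global desilylation with Bu4NF should give (all-E,3R,4S,5R,6R,3'R,4'S,5'R,6'R)-5,6,5',6'-tetrahydro-β,β-carotene-3,4,3',4'-tetrol F8. Bu2SnO (MeOH, reflux) should form the 3,4:3',4'-bis(dibutylstannylene) acetal of that tetrol F9. This acetal should direct SO3·NMe3 (DMF, rt) to the equatorial O4 oxygen of each cis-diol and give the bis(trimethylammonium) 4,4'-disulfate of the tetrol F10. Cation exchange as in step 16 should then give 26.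

Further compounds
F1 | step 7 | methyl (1R,2R,3R,4S)-3,4-epoxy-2,6,6-trimethylcyclohexane-1-carboxylate (oxirane on the face of the ring methyl, anti to the ester) | COC(=O)[C@@H]1[C@@H](C)[C@H]2O[C@H]2CC1(C)C
F2 | step 7 | methyl (1R,2R,3R,4R)-4-acetoxy-3-hydroxy-2,6,6-trimethylcyclohexane-1-carboxylate | COC(=O)[C@@H]1[C@@H](C)[C@@H](O)[C@H](OC(C)=O)CC1(C)C
F3 | step 7 | methyl (1R,2R,4R)-4-acetoxy-2,6,6-trimethyl-3-oxocyclohexane-1-carboxylate | COC(=O)[C@@H]1[C@@H](C)C(=O)[C@H](OC(C)=O)CC1(C)C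
F4 | step 13 | (1R,2S,3R,4R)-4-(iodomethyl)-3,5,5-trimethyl-2-[(triethylsilyl)oxy]cyclohexan-1-ol | IC[C@@H]1[C@@H](C)[C@H](O[Si](CC)(CC)CC)[C@H](O)CC1(C)C
F5 | step 13 | tert-butyl{[(1R,2S,3R,4R)-4-(iodomethyl)-3,5,5-trimethyl-2-[(triethylsilyl)oxy]cyclohexyl]oxy}dimethylsilane | IC[C@@H]1[C@@H](C)[C@H](O[Si](CC)(CC)CC)[C@H](O[Si](C)(C)C(C)(C)C)CC1(C)C
F6 | step 13 | {[(1R,2R,3S,4R)-4-[(tert-butyldimethylsilyl)oxy]-2,6,6-trimethyl-3-[(triethylsilyl)oxy]cyclohexyl]methyl}triphenylphosphonium iodide | [I-].c1ccccc1[P+](c1ccccc1)(c1ccccc1)C[C@@H]1[C@@H](C)[C@H](O[Si](CC)(CC)CC)[C@H](O[Si](C)(C)C(C)(C)C)CC1(C)C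
F7 | step 13 | (7Z,7'Z) isomer of 22 | CC(/C=C/C=C(C)/C=C\[C@@H]1[C@@H](C)[C@H](O[Si](CC)(CC)CC)[C@H](O[Si](C)(C)C(C)(C)C)CC1(C)C)=C\C=C\C=C(C)\C=C\C=C(C)\C=C/[C@@H]1[C@@H](C)[C@H](O[Si](CC)(CC)CC)[C@H](O[Si](C)(C)C(C)(C)C)CC1(C)C
F8 | step 16 | (all-E,3R,4S,5R,6R,3'R,4'S,5'R,6'R)-5,6,5',6'-tetrahydro-β,β-carotene-3,4,3',4'-tetrol | CC(/C=C/C=C(C)/C=C/[C@@H]1[C@@H](C)[C@H](O)[C@H](O)CC1(C)C)=C\C=C\C=C(C)\C=C\C=C(C)\C=C\[C@@H]1[C@@H](C)[C@H](O)[C@H](O)CC1(C)C
F9 | step 16 | 3,4:3',4'-bis(dibutylstannylene) acetal of F8 | CC(/C=C/C=C(C)/C=C/[C@@H]1[C@@H](C)[C@@H]2O[Sn](CCCC)(CCCC)O[C@@H]2CC1(C)C)=C\C=C\C=C(C)\C=C\C=C(C)\C=C\[C@@H]1[C@@H](C)[C@@H]2O[Sn](CCCC)(CCCC)O[C@@H]2CC1(C)C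
F10 | step 16 | bis(trimethylammonium) (all-E,3R,4S,5R,6R,3'R,4'S,5'R,6'R)-3,3'-dihydroxy-5,6,5',6'-tetrahydro-β,β-carotene-4,4'-diyl disulfate | CC(/C=C/C=C(C)/C=C/[C@@H]1[C@@H](C)[C@H](OS(=O)(=O)[O-])[C@H](O)CC1(C)C)=C\C=C\C=C(C)\C=C\C=C(C)\C=C\[C@@H]1[C@@H](C)[C@H](OS(=O)(=O)[O-])[C@H](O)CC1(C)C.C[NH+](C)C.C[NH+](C)C
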